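The product, monomer in chains, grows while growing radical is present, and that presence can be counted in lifetimes of free monomer.

free monomer 20 mM; protic impurity 2.00 mM; initiator 1.0 mM; time 2.5 d

    initiator → 2 initiating radical (k1 = 0.038 min⁻¹)
    free monomer + initiating radical → growing radical + monomer in chains (k2 = 19000 M⁻¹ s⁻¹)
    free monomer + growing radical → monomer in chains + growing radical, rate k3*[growing radical]*[free monomer] (k3 = 29000 M⁻¹ min⁻¹)
    2 growing radical → dead chain (k4 = 2.4 × 10⁶ M⁻¹ s⁻¹)
    protic impurity + free monomer → quenched substrate (k5 = 18 M⁻¹ min⁻¹)
    monomer in chains → over-reaction product (k6 = 2.1 × 10⁻⁵ min⁻¹)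

- a doubled species enters its step squared and goes two at a time
- the average divides the monomer in chains by the number of chains, living and dead together; two radicals that join make one chain
- run time (flask): 2.5 d

- average number of monomer units in a chain (living and dead chains, two that joined counted as one) at 2.5 d
- part of the free monomer that has reacted at 2.5 d

Let I be the initiator and R the growing radical. Making and losing R balance in a steady state:

2·0.038 min⁻¹·I = 2·2.4 × 10⁶ M⁻¹ s⁻¹·R·R, which gives R = 5.14 × 10⁻⁴ mM at the charge of I.

R follows the square root of I, so its lifetime L is 2 lifetimes of initiator, and free monomer falls pseudo-first-order while R lasts: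

L = 52.6 min
m = 1/(29000 M⁻¹ min⁻¹·R) = 67.1 min

You carry W = L/m, the reach: the number of free-monomer lifetimes that the charge of initiator can buy. Here W = 0.784, and L is shorter than m.

At its charge of free monomer, protic impurity has a half-life of 1.93 min, shorter than the 0.30 h of initiator, so I take its 2.00 mM off at the start. Initiation draws its free monomer while the reach is being spent; weighted by the reach still ahead, that costs:

A = 4·I·[1 − e^(−W)·(1 + W)]/(W·W) = 1.21 mM
Free monomer left = (20 mM − 2.00 mM)·e^(−W) − A = 7.01 mM, or 35.1% of the charge

The neighbour charged with 0.40 mM of initiator differs in that charge and has the same L, but its lower R stretches m to 106 min. Its reach is 0.496, with A = 0.579 mM, so I reckon that it keeps 51.9%, more than I reckon for this flask.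

The forecast gives 10.2 units per chain and 65.2% reacted, holding that “Growing radicals sit at steady state”.

The flask gives 10.2 units per chain and 65.2% reacted.

A reach of 0.784 put free monomer at 35.1% of its charge, and this flask holds 34.8%; the reach of 0.496 put the neighbour at 51.9%, and it holds 51.7%, with 17.8 units per chain. The chain length of this flask comes in part from the using up of initiator and in part from the hour of reading. With the initiator kept from being used up, the average falls from 10.2 to 4.35, and read at 25.0 d it is 5.19.

All constants were chosen freely; what happens was integrated by code.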